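The pyran ring F of the lower unit (O1–C2–C3–C4–C4a–C8a, fused to phloroglucinol ring D) is disconnected at C3–C4 and O1–C2 into an o-quinone methide of ring D, which already carries the robinetinidol unit at C8, and a Z-enol gallate. One hetero-Diels–Alder step closes ring F through the C3–C4 bond, sets C2 and C3 cis from the Z geometry and brings in the gallate and ring E. It exploits the cis 2-aryl-3-acyloxy pattern on the C4H2–C3H(O)–C2H(Ar)–O1 chain. The precursor is a phenolic Mannich base of a 4-arylflavan-3-ol, made from (+)-dihydrorobinetin and 3,5-bis(benzyloxy)phenol.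

Key step: step 7

Assumption: (+)-dihydrorobinetin (2R,3R) is taken as a purchasable natural flavanonol.
Abbreviations: TBP = 3,4,5-tris(benzyloxy)phenyl; Fl = (2R,3S,4S)-7-benzyloxy-3-hydroxy-2-(TBP)chroman-4-yl. Rings A, C, B belong to the upper unit and rings D, F, E to the lower unit; atoms carry flavan numbers.

Step 1
Reactants: 1 (+)-dihydrorobinetin
Product: 2 (2R,3R)-7-benzyloxy-3-hydroxy-2-(TBP)chroman-4-one
Conditions: BnBr (4.4 equiv), K2CO3, DMF, 0 °C to rt, argon
Reagents that add atoms: benzyl bromide BrCc1ccccc1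
Why: Williamson O-benzylation in which K2CO3 deprotonates only the four phenols, so the secondary 3-OH stays free, and the mild base under argon should leave the 2R,3R centres of the natural product untouched.

Step 2
Reactants: 2 (2R,3R)-7-benzyloxy-3-hydroxy-2-(TBP)chroman-4-one
Product: 3 (2R,3S,4R)-7-benzyloxy-2-(TBP)chromane-3,4-diol
Conditions: NaBH4, THF/EtOH, 0 °C
Reagents that add atoms: none
Why: NaBH4 reduction of the aryl ketone by axial hydride attack on the half-chair with equatorial 2-aryl and 3-OH groups should give mainly the all-equatorial 2,3-trans-3,4-trans (4R) diol, and the C4 configuration is not critical because this centre is ionised in step 3.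

Step 3
Reactants: 3 (2R,3S,4R)-7-benzyloxy-2-(TBP)chromane-3,4-diol; 4 3,5-bis(benzyloxy)phenol (3 equiv)
Product: 5 (2R,3S,4S)-7-benzyloxy-4-[2,4-bis(benzyloxy)-6-hydroxyphenyl]-2-(TBP)chroman-3-ol
Conditions: BF3·OEt2 (0.3 equiv), 4 Å MS, CH2Cl2, −40 to 0 °C
Reagents that add atoms: none
Why: Friedel–Crafts alkylation in which the C4 hydroxyl leaves as water to give the C4 benzylic cation (stabilised by O1 and the 7-benzyloxy group), captured by the phloroglucinol-type ring of 4 at the carbon ortho to its free OH; attack anti to the C3–OH of the 2,3-trans cation should set 4S (3,4-trans, 4α), and the excess of 4 outcompetes self-condensation of 3.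

Step 4
Reactants: 5 (2R,3S,4S)-7-benzyloxy-4-[2,4-bis(benzyloxy)-6-hydroxyphenyl]-2-(TBP)chroman-3-ol
Product: 6 3,5-bis(benzyloxy)-2-[(dimethylamino)methyl]-6-(Fl)phenol
Conditions: 37% aq. CH2O, 40% aq. Me2NH, EtOH/THF, rt to 45 °C
Reagents that add atoms: formaldehyde C=O; dimethylamine CNC
Why: Phenolic Mannich reaction in which the hydrogen-bonded phenol directs the iminium ion to the one free ortho carbon (future C4a), installing the future C4 as CH2NMe2 without forming a stereocentre.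

Step 5
Reactants: 7 3,4,5-tris(benzyloxy)benzaldehyde
Product: 8 1,2,3-tris(benzyloxy)-5-ethynylbenzene
Conditions: dimethyl (1-diazo-2-oxopropyl)phosphonate, K2CO3, MeOH/THF, 0 °C to rt
Reagents that add atoms: Ohira–Bestmann reagent CC(=O)C(=[N+]=[N-])P(=O)(OC)OC
Why: Seyferth–Gilbert homologation with the Ohira–Bestmann reagent turns the aryl aldehyde into the terminal alkyne under mild base that the benzyl ethers tolerate.

Step 6
Reactants: 8 1,2,3-tris(benzyloxy)-5-ethynylbenzene; 9 3,4,5-tris(benzyloxy)benzoic acid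
Product: 10 (Z)-2-(TBP)ethenyl 3,4,5-tris(benzyloxy)benzoate
Conditions: Ru(2-methylallyl)2(dppb) (3 mol%; dppb = Ph2P(CH2)4PPh2), toluene, 65 °C
Reagents that add atoms: none
Why: Ru-catalysed anti-Markovnikov hydro-oxycarbonylation of a terminal alkyne through a ruthenium vinylidene, the carboxylate adding to the terminal carbon so that the enol ester should form with the Z geometry that later becomes the cis C2/C3 relationship.

Step 7
Reactants: 6 3,5-bis(benzyloxy)-2-[(dimethylamino)methyl]-6-(Fl)phenol; 10 (Z)-2-(TBP)ethenyl 3,4,5-tris(benzyloxy)benzoate (2.5 equiv)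
Product: 13 dodeca-O-benzyl robinetinidol-(4α→8)-epigallocatechin 3-O-gallate, via ammonium iodide 11 (not isolated), via o-quinone methide 12 (not isolated)
Conditions: MeI, THF, rt, then evaporate; 10 (2.5 equiv), K2CO3, MeCN/toluene, 60 °C, sealed vessel
Reagents that add atoms: none
Why: Proposed new method: deprotonation of ammonium phenol 11 expels trimethylamine to give the neutral o-quinone methide 12 (1-oxadiene O1=C8a–C4a=C4 on ring D), which should add the Z-enol ester 10 in an inverse-electron-demand hetero-Diels–Alder reaction; the closest known reaction type is the thermal [4+2] of o-quinone methides with β-substituted styrenes that gives 2-aryl-3-substituted chromans, here extended to a β-acyloxystyrene. Ring F is closed by this intermolecular [4+2] cycloaddition, concerted and asynchronous, with C4–C3 forming ahead of O1–C2 on the same face. C2 and C3 should come out cis because the Z geometry of 10 is transferred suprafacially, and 12 is generated without acid to avoid a stepwise cation and acyloxonium route to the trans isomer. The absolute sense (2R,3R) depends on which face of 12 is attacked and is controlled only by the resident (2R,3S,4S)-flavanyl group on C8 next to O1, so the 2S,3S cis diastereomer is expected as a separable by-product. The step needs the orientation aryl carbon to O1 and acyloxy carbon to C4, which should be favoured because the trialkoxyphenyl group stabilises positive charge at C2 while the ester oxygen is only a weak, cross-conjugated donor. Excess 10 and slow release of 12 should keep oligomerisation of the o-quinone methide down.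

Step 8
Reactants: 13 dodeca-O-benzyl robinetinidol-(4α→8)-epigallocatechin 3-O-gallate
Product: 14 robinetinidol-(4α→8)-epigallocatechin 3-O-gallate (CNP0269431.1)
Conditions: H2 (1 atm), Pd(OH)2/C, THF/MeOH, rt
Reagents that add atoms: none
Why: Hydrogenolysis of the twelve aryl benzyl ethers over Pd(OH)2/C under neutral conditions, which in catechin gallate chemistry leaves the flavan C2–O1 bonds, the interflavan C4–C8 bond, the gallate ester and all five stereocentres untouched.

Compound list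

1 | (+)-dihydrorobinetin, (2R,3R)-3,7-dihydroxy-2-(3,4,5-trihydroxyphenyl)chroman-4-one | O=C1c2ccc(O)cc2O[C@H](c2cc(O)c(O)c(O)c2)[C@H]1O | starting material
2 | (2R,3R)-7-benzyloxy-3-hydroxy-2-[3,4,5-tris(benzyloxy)phenyl]chroman-4-one | O=C1c2ccc(OCc3ccccc3)cc2O[C@H](c2cc(OCc3ccccc3)c(OCc3ccccc3)c(OCc3ccccc3)c2)[C@H]1O | intermediate
3 | (2R,3S,4R)-7-benzyloxy-2-[3,4,5-tris(benzyloxy)phenyl]chromane-3,4-diol (2,3-trans-3,4-trans) | O[C@@H]1c2ccc(OCc3ccccc3)cc2O[C@H](c2cc(OCc3ccccc3)c(OCc3ccccc3)c(OCc3ccccc3)c2)[C@H]1O | intermediate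
4 | 3,5-bis(benzyloxy)phenol | Oc1cc(OCc2ccccc2)cc(OCc2ccccc2)c1 | starting material
5 | (2R,3S,4S)-7-benzyloxy-4-[2,4-bis(benzyloxy)-6-hydroxyphenyl]-2-[3,4,5-tris(benzyloxy)phenyl]chroman-3-ol (2,3-trans-3,4-trans; equals 3,5-bis(benzyloxy)-2-(Fl)phenol) | Oc1cc(OCc2ccccc2)cc(OCc2ccccc2)c1[C@@H]1c2ccc(OCc3ccccc3)cc2O[C@H](c2cc(OCc3ccccc3)c(OCc3ccccc3)c(OCc3ccccc3)c2)[C@H]1O | intermediate
6 | 3,5-bis(benzyloxy)-2-[(dimethylamino)methyl]-6-(Fl)phenol | CN(C)Cc1c(O)c([C@@H]2c3ccc(OCc4ccccc4)cc3O[C@H](c3cc(OCc4ccccc4)c(OCc4ccccc4)c(OCc4ccccc4)c3)[C@H]2O)c(OCc2ccccc2)cc1OCc1ccccc1 | intermediate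
7 | 3,4,5-tris(benzyloxy)benzaldehyde | O=Cc1cc(OCc2ccccc2)c(OCc2ccccc2)c(OCc2ccccc2)c1 | starting material
8 | 1,2,3-tris(benzyloxy)-5-ethynylbenzene | C#Cc1cc(OCc2ccccc2)c(OCc2ccccc2)c(OCc2ccccc2)c1 | intermediate
9 | 3,4,5-tris(benzyloxy)benzoic acid | OC(=O)c1cc(OCc2ccccc2)c(OCc2ccccc2)c(OCc2ccccc2)c1 | starting material
10 | (Z)-2-[3,4,5-tris(benzyloxy)phenyl]ethenyl 3,4,5-tris(benzyloxy)benzoate | O=C(O/C=C\c1cc(OCc2ccccc2)c(OCc2ccccc2)c(OCc2ccccc2)c1)c1cc(OCc2ccccc2)c(OCc2ccccc2)c(OCc2ccccc2)c1 | intermediate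
11 | {[4,6-bis(benzyloxy)-2-hydroxy-3-(Fl)phenyl]methyl}trimethylammonium iodide | C[N+](C)(C)Cc1c(O)c([C@@H]2c3ccc(OCc4ccccc4)cc3O[C@H](c3cc(OCc4ccccc4)c(OCc4ccccc4)c(OCc4ccccc4)c3)[C@H]2O)c(OCc2ccccc2)cc1OCc1ccccc1.[I-] | intermediate (not isolated)
12 | 3,5-bis(benzyloxy)-6-methylidene-2-(Fl)cyclohexa-2,4-dien-1-one (o-quinone methide) | C=C1C(=O)C([C@@H]2c3ccc(OCc4ccccc4)cc3O[C@H](c3cc(OCc4ccccc4)c(OCc4ccccc4)c(OCc4ccccc4)c3)[C@H]2O)=C(OCc2ccccc2)C=C1OCc1ccccc1 | intermediate (not isolated)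
13 | (2R,3R)-5,7-bis(benzyloxy)-8-(Fl)-2-[3,4,5-tris(benzyloxy)phenyl]chroman-3-yl 3,4,5-tris(benzyloxy)benzoate (2,3-cis) | O=C(O[C@@H]1Cc2c(OCc3ccccc3)cc(OCc3ccccc3)c([C@@H]3c4ccc(OCc5ccccc5)cc4O[C@H](c4cc(OCc5ccccc5)c(OCc5ccccc5)c(OCc5ccccc5)c4)[C@H]3O)c2O[C@@H]1c1cc(OCc2ccccc2)c(OCc2ccccc2)c(OCc2ccccc2)c1)c1cc(OCc2ccccc2)c(OCc2ccccc2)c(OCc2ccccc2)c1 | intermediate
14 | (2R,3R)-5,7-dihydroxy-8-[(2R,3S,4S)-3,7-dihydroxy-2-(3,4,5-trihydroxyphenyl)chroman-4-yl]-2-(3,4,5-trihydroxyphenyl)chroman-3-yl 3,4,5-trihydroxybenzoate | O=C(O[C@@H]1Cc2c(O)cc(O)c([C@@H]3c4ccc(O)cc4O[C@H](c4cc(O)c(O)c(O)c4)[C@H]3O)c2O[C@@H]1c1cc(O)c(O)c(O)c1)c1cc(O)c(O)c(O)c1 | target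

Total step count: 8. Longest linear sequence: 6 steps (steps 1, 2, 3, 4, 7, 8); steps 5 and 6 form the second branch.

Steps most likely to fail

1. Step 7 (proposed new method). The enol ester may add in the opposite orientation, with the ester oxygen rather than the aryl group directing. The dienophile may attack the undesired face of 12. A stepwise ionic addition may erode the cis geometry. The o-quinone methide may oligomerise, or be captured by the free 3-OH of the flavanyl group, faster than it is trapped by 10. The fallback uses known reaction types, sets out from phenol 5 and comes back to the route at target 14. Magnesium-mediated ortho-formylation of 5 (MgCl2, Et3N, paraformaldehyde, MeCN, reflux) would give salicylaldehyde F1, and Wittig methylenation with excess Ph3P=CH2 in THF would give vinylphenol F2. In parallel, aldehyde 7 would be converted in one pot (ethynylmagnesium bromide, then acetic anhydride) into racemic propargylic acetate F3. Copper-catalysed asymmetric propargylic etherification of F2 with F3 (CuOTf, chiral pybox ligand, iPr2NEt, using the ligand antipode that delivers the S ether) would set the future C2 under catalyst control and give propargyl aryl ether F4. Ru-catalysed Markovnikov addition of acid 9 to the alkyne ([RuCl2(p-cymene)]2, P(2-furyl)3, Na2CO3, toluene) would give enol gallate F5. Ring-closing metathesis with the second-generation Grubbs catalyst would then close ring F through the same C3–C4 bond, as a C3=C4 double bond, and give chromenyl gallate F6. Hydrogenation of F6 under the conditions of step 8 should add hydrogen to C3=C4 from the face opposite the C2 aryl group, giving the 2,3-cis gallate while the benzyl groups are removed, and so lead to 14.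

2. Step 3. C-alkylation para to the phenol OH or O-alkylation may compete, some attack syn to the 3-OH would give the 4β epimer, and diol 3 may self-condense through its own ring A. The fallback sets out from diol 3 and comes back at phenol 5. Acetylation (Ac2O, pyridine) would give diacetate F7. Coupling of F7 with 4 under TMSOTf in CH2Cl2 at −78 °C would give 3-O-acetate F8: the 4-acetate is the leaving group, and the 3-acetate bridges the C4 cation as an acetoxonium ion and blocks the cis face, so the arene must enter trans, while no free hydroxyl is present to self-condense. Methanolysis (K2CO3, MeOH) would return 5.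

3. Step 4. Aminomethylation may occur at the carbon para to the phenol OH, between the two benzyloxy groups, and the Mannich base may lose amine on purification. The fallback sets out from phenol 5 and comes back at 13 through the same o-quinone methide 12. Condensation of 5 with PhB(OH)2 and paraformaldehyde (cat. EtCO2H, toluene, reflux with water removal) would give benzodioxaborin F9, in which boron ties the phenol oxygen to the formaldehyde carbon so that only ortho C–C bond formation is possible. Transesterification with propane-1,3-diol would release salicyl alcohol F10. Heating F10 with 10 in o-xylene over 4 Å MS at 130 °C would dehydrate it to 12, which adds 10 as in step 7 to give 13.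

Further compounds

F1 | step 7 | 4,6-bis(benzyloxy)-2-hydroxy-3-(Fl)benzaldehyde | O=Cc1c(O)c([C@@H]2c3ccc(OCc4ccccc4)cc3O[C@H](c3cc(OCc4ccccc4)c(OCc4ccccc4)c(OCc4ccccc4)c3)[C@H]2O)c(OCc2ccccc2)cc1OCc1ccccc1
F2 | step 7 | 3,5-bis(benzyloxy)-2-(Fl)-6-vinylphenol | C=Cc1c(O)c([C@@H]2c3ccc(OCc4ccccc4)cc3O[C@H](c3cc(OCc4ccccc4)c(OCc4ccccc4)c(OCc4ccccc4)c3)[C@H]2O)c(OCc2ccccc2)cc1OCc1ccccc1
F3 | step 7 | racemic 1-[3,4,5-tris(benzyloxy)phenyl]prop-2-yn-1-yl acetate | CC(=O)OC(C#C)c1cc(OCc2ccccc2)c(OCc2ccccc2)c(OCc2ccccc2)c1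
F4 | step 7 | (S)-1-(TBP)prop-2-yn-1-yl ether of vinylphenol F2 | C=Cc1c(O[C@@H](C#C)c2cc(OCc3ccccc3)c(OCc3ccccc3)c(OCc3ccccc3)c2)c([C@@H]2c3ccc(OCc4ccccc4)cc3O[C@H](c3cc(OCc4ccccc4)c(OCc4ccccc4)c(OCc4ccccc4)c3)[C@H]2O)c(OCc2ccccc2)cc1OCc1ccccc1
F5 | step 7 | (R)-3-[3,5-bis(benzyloxy)-2-(Fl)-6-vinylphenoxy]-3-(TBP)prop-1-en-2-yl 3,4,5-tris(benzyloxy)benzoate | C=Cc1c(O[C@@H](C(=C)OC(=O)c2cc(OCc3ccccc3)c(OCc3ccccc3)c(OCc3ccccc3)c2)c2cc(OCc3ccccc3)c(OCc3ccccc3)c(OCc3ccccc3)c2)c([C@@H]2c3ccc(OCc4ccccc4)cc3O[C@H](c3cc(OCc4ccccc4)c(OCc4ccccc4)c(OCc4ccccc4)c3)[C@H]2O)c(OCc2ccccc2)cc1OCc1ccccc1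
F6 | step 7 | (2R)-5,7-bis(benzyloxy)-8-(Fl)-2-(TBP)-2H-chromen-3-yl 3,4,5-tris(benzyloxy)benzoate | O=C(OC1=Cc2c(OCc3ccccc3)cc(OCc3ccccc3)c([C@@H]3c4ccc(OCc5ccccc5)cc4O[C@H](c4cc(OCc5ccccc5)c(OCc5ccccc5)c(OCc5ccccc5)c4)[C@H]3O)c2O[C@@H]1c1cc(OCc2ccccc2)c(OCc2ccccc2)c(OCc2ccccc2)c1)c1cc(OCc2ccccc2)c(OCc2ccccc2)c(OCc2ccccc2)c1
F7 | step 3 | (2R,3R,4R)-7-benzyloxy-2-(TBP)chromane-3,4-diyl diacetate (2,3-trans-3,4-trans, same geometry as 3; the C3 descriptor changes only through the priority rules) | CC(=O)O[C@@H]1c2ccc(OCc3ccccc3)cc2O[C@H](c2cc(OCc3ccccc3)c(OCc3ccccc3)c(OCc3ccccc3)c2)[C@H]1OC(C)=O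
F8 | step 3 | (2R,3S,4S)-7-benzyloxy-4-[2,4-bis(benzyloxy)-6-hydroxyphenyl]-2-(TBP)chroman-3-yl acetate | Oc1cc(OCc2ccccc2)cc(OCc2ccccc2)c1[C@@H]1c2ccc(OCc3ccccc3)cc2O[C@H](c2cc(OCc3ccccc3)c(OCc3ccccc3)c(OCc3ccccc3)c2)[C@H]1OC(C)=O
F9 | step 4 | 5,7-bis(benzyloxy)-8-(Fl)-2-phenyl-4H-1,3,2-benzodioxaborin | B1(c2ccccc2)OCc2c(OCc3ccccc3)cc(OCc3ccccc3)c([C@@H]3c4ccc(OCc5ccccc5)cc4O[C@H](c4cc(OCc5ccccc5)c(OCc5ccccc5)c(OCc5ccccc5)c4)[C@H]3O)c2O1
F10 | step 4 | 3,5-bis(benzyloxy)-2-(Fl)-6-(hydroxymethyl)phenol | OCc1c(O)c([C@@H]2c3ccc(OCc4ccccc4)cc3O[C@H](c3cc(OCc4ccccc4)c(OCc4ccccc4)c(OCc4ccccc4)c3)[C@H]2O)c(OCc2ccccc2)cc1OCc1ccccc1
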